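Remark on the chemistry: the lactol carbon of 6 forms as a mixture of anomers and is left unspecified, because step 3 removes it. The absolute sense of step 2 is assigned from the usual steric shielding model of diarylprolinol silyl ether iminium ions, not from a measured result. One molecule of the dimer 3 dissociates to two molecules of 4; one is built into 6 and the other is left over. ArS stands for 3-methoxy-4-[(triisopropylsilyl)oxy]phenyl.

## Structural features

The target (the lignan olivil) is an oxolane carrying two guaiacyl rings; its atoms are called O1, C2 (bearing an aryl group), C3 (bearing C7H2OH), C4 (bearing OH and the benzylic C6H2-aryl) and C5H2. C2, C3 and C4 are contiguous stereocentres, (2S,3R,4S) in this numbering, with the aryl group on C2 trans to C7, C7 cis to C6, and the tertiary hydroxyl on C4 trans to C7 and cis to the aryl group. C4 is fully substituted (OH, C3, C5, C6), so its configuration cannot be corrected once set. A nucleophile adding to a C4 ketone would enter anti to the C3 substituent and give the wrong epimer, which makes C4 relative to C3 the real difficulty. The C2–O1 bond is a p-hydroxybenzylic ether (prone to ionisation, epimerisation and hydrogenolysis) and the free phenols are oxidation-sensitive, so late acid, hydrogenation and oxidants are avoided. The key step exploits two features: C4 with its hydroxyl, flanked by C5H2–O1 and C6H2, is a masked 1,3-dihydroxyacetone, and C6 is cis to C7. C6 and C7 can therefore be tied through oxygen into a second, cis-fused five-membered ring (ring B) at the lactol level, and that ring fixes C4. The second aryl ring is then only a substituent on C6 and can be added last.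

## Logic of the disconnections

16 to 15: the three O–Si bonds are cut. The phenols and the C7 hydroxyl are masked so that alkoxide, Grignard and fluoride steps are possible; the forward step must free them without acid or hydrogen, because of the C2–O1 benzylic ether.

15 to 11 and 14: the C6–C(aryl) bond is cut. C6 is the unsubstituted carbon of a spiro-oxirane on C4, so an aryl nucleophile can be joined without touching the configured C4–O bond. The gain is the removal of one whole aryl unit from the stereochemical problem. The forward step must attack only the CH2 carbon and must outrun rearrangement of the 2,2-disubstituted oxirane.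

11 to 7 (through 10, 9 and 8): the C6–O bond of the oxirane and the O–Si bond at C7 are cut. This leaves a triol whose two primary hydroxyls must be told apart. The one on C6 is vicinal to the C4 hydroxyl and the one on C7 is not, so a five-membered tin acetal (8) can activate C6–OH alone. The forward steps must sulfonylate only C6–OH and must mask C7–OH before C6 becomes electrophilic, since C7–O is placed for a 5-exo attack on C6.

7 to 6: the C7–H bond added by hydride is cut, which returns C7 to the lactol level and re-forms ring B (C7–O–C6). The forward step must reduce the lactol without retro-aldol of its open form.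

6 to 2 and 3 (through 5 and 4), the key disconnection: the bonds O1–C2 and C3–C4 of ring A and the C7–O bond of ring B are cut. The bicycle falls apart into an enal that supplies C2, C3 and C7 and a symmetric three-carbon ketol that supplies C5, C4, C6 and O1. All three stereocentres and both rings arise from two achiral, commercial-type partners in one operation. The forward step must add oxygen to one face of C2, close C3–C4 trans to the aryl group, and deliver the C4 epimer with C6 cis to C7.

2 to 1, and 14 to 13 to 12: only O–Si and C–Mg bonds are cut; both phenols are commercial.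

## Other disconnections considered

Alternative 1: the first idea is to cut C4–C6 and add ArSCH2MgCl, alone or with CeCl3, to the oxolan-3-one A1. A nucleophile should approach the ketone anti to the substituent on the adjacent C3, which puts the benzyl group trans to C7 and gives A2, the C4 epimer of 15. Chelation through the C7 oxygen might reverse this but offers no firm control. A1 is also a β-alkoxy ketone with an acidic C3–H, open to epimerisation and to E1cB cleavage of C2–O1, and making it needs a multistep aldol sequence. The chosen plan sets C4 by ring fusion, not by face selection.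

Alternative 2: the same amine-catalysed domino could unite two C6–C3 units directly, with the benzyl ketol A3 in place of 4, giving aldehyde A4 and the target several steps earlier. Here nothing traps C4. In the ring-closing aldol either the benzylic CH2 or C5H2 must sit between the iminium carbon and C2, and two CH2 groups differ little. At equilibrium the larger benzyl group should prefer to lie trans to the formyl group, which is epimer A5. A tertiary carbinol set wrongly cannot be repaired, so the longer route with the lactol trap is preferred.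

Alternative 3: cut the C4–OH bond and hydroxylate lariciresinol A6 late, by a C–H oxidant or a hydroxylase. The C4–H bond is tertiary and unactivated, and it competes with the benzylic C6–H2, the doubly activated C2–H and the electron-rich arenes. No reagent or enzyme class is known to prefer it with retention, so the step cannot be defended.

Key step: step 2

## Route

Step 1
Reactants: 1 (E)-3-(4-hydroxy-3-methoxyphenyl)prop-2-enal (coniferaldehyde)
Product: 2 (E)-3-ArS-prop-2-enal
Conditions: TIPSCl, imidazole, DMF, 0 °C to rt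
Reagents that add atoms: chlorotri(propan-2-yl)silane, CC(C)[Si](Cl)(C(C)C)C(C)C
Why: Standard phenol silylation; the bulky silyl ether should survive NaBH4, alkoxide and Grignard conditions and leaves the enal free for iminium activation. No stereocentre is formed.

Step 2
Reactants: 2 (E)-3-ArS-prop-2-enal; 3 2,5-bis(hydroxymethyl)-1,4-dioxane-2,5-diol (1,3-dihydroxyacetone dimer)
Product: 6 (3aS,6S,6aR)-6-ArS-tetrahydro-1H,3H-furo[3,4-c]furan-1,3a(4H)-diol (anomeric mixture at C1), via 1,3-dihydroxypropan-2-one 4 (not isolated), via oxolane-3-carbaldehyde aldol adduct 5 (not isolated)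
Conditions: 3 (1.0 equiv, a source of 2 equiv of 4), (S)-2-{bis[3,5-bis(trifluoromethyl)phenyl][(trimethylsilyl)oxy]methyl}pyrrolidine (20 mol%), PhCO2H (20 mol%), CHCl3, rt
Reagents that add atoms: none
Why: The dimer 3 dissociates in solution to two molecules of 4, of which one is incorporated and the other is left over. The amine condenses with 2 to an (E), s-trans iminium ion whose diaryl(silyloxy)methyl group covers one face, so a hydroxyl of 4 adds to C2 from the open Si face (oxa-Michael), which should fix C2 as S. The resulting enamine attacks the tethered ketone on the same open face and closes ring A by a 5-(enolexo)-exo-trig aldol that forms C3–C4 with the formyl group trans to the aryl group, which is also the equilibrium arrangement because C3 stays epimerisable; hydrolysis then releases 5 and the catalyst. C4 is fixed by ring B: only the epimer whose free C6H2OH is cis to the formyl carbon C7 can close to the cis-fused lactol by 5-exo-trig addition to C=O, while the other epimer stays an open β-hydroxy aldehyde that can return by amine-mediated retro-aldol, so the material should be channelled to 6. The closest known reaction type is the diarylprolinol silyl ether-catalysed domino oxa-Michael/aldol/hemiacetalisation of enals with 1,3-dihydroxyacetone. The step needs O- over C-alkylation of the ketol, addition over E1cB loss of water from 5 (the aldehyde is masked as the lactol as soon as it forms), and face control at C2 by the catalyst. Because 4 is symmetric, its two hydroxyls and the two arms of the ketone are equivalent until the aldol, so no regiochemical question arises.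

Step 3
Reactants: 6 (3aS,6S,6aR)-6-ArS-tetrahydro-1H,3H-furo[3,4-c]furan-1,3a(4H)-diol
Product: 7 (3R,4R,5S)-5-ArS-3,4-bis(hydroxymethyl)oxolan-3-ol
Conditions: NaBH4, MeOH, 0 °C
Reagents that add atoms: none
Why: NaBH4 reduces the lactol through its open hydroxy aldehyde tautomer, giving C7H2OH and freeing C6H2OH; low temperature should keep retro-aldol slow. C2, C3 and C4 are not touched.

Step 4
Reactants: 7 (3R,4R,5S)-5-ArS-3,4-bis(hydroxymethyl)oxolan-3-ol
Product: 9 [(3S,4R,5S)-5-ArS-3-hydroxy-4-(hydroxymethyl)oxolan-3-yl]methyl 4-methylbenzenesulfonate, via dibutylstannylene acetal 8 (not isolated)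
Conditions: Bu2SnO (1.05 equiv), toluene, reflux, Dean–Stark; then TsCl (1.05 equiv), CH2Cl2, 0 °C to rt
Reagents that add atoms: 4-methylbenzenesulfonyl chloride, Cc1ccc(cc1)S(Cl)(=O)=O; dibutyltin oxide, CCCC[Sn](=O)CCCC (its atoms stay only in 8)
Why: Regioselective sulfonylation through a stannylene acetal: tin bridges the vicinal C4/C6 diol as a five-membered dioxastannolane and its primary oxygen is the nucleophilic one. Without amine base the unactivated C7 hydroxyl should not react with the sulfonyl chloride. No stereocentre is affected.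

Step 5
Reactants: 9 [(3S,4R,5S)-5-ArS-3-hydroxy-4-(hydroxymethyl)oxolan-3-yl]methyl 4-methylbenzenesulfonate
Product: 10 [(3S,4R,5S)-5-ArS-4-{[tert-butyl(dimethyl)silyl]oxymethyl}-3-hydroxyoxolan-3-yl]methyl 4-methylbenzenesulfonate
Conditions: TBSCl, imidazole, DMF, 0 °C to rt
Reagents that add atoms: tert-butyl(chloro)dimethylsilane, CC(C)(C)[Si](C)(C)Cl
Why: Silylation with TBSCl/imidazole is selective for the primary hydroxyl over the tertiary one. Masking C7–OH prevents its 5-exo attack on C6 in steps 6 and 9.

Step 6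
Reactants: 10 [(3S,4R,5S)-5-ArS-4-{[tert-butyl(dimethyl)silyl]oxymethyl}-3-hydroxyoxolan-3-yl]methyl 4-methylbenzenesulfonate
Product: 11 (3R,6S,7R)-6-ArS-7-{[tert-butyl(dimethyl)silyl]oxymethyl}-1,5-dioxaspiro[2.4]heptane
Conditions: NaH (1.2 equiv), THF, 0 °C to rt
Reagents that add atoms: none
Why: Intramolecular Williamson etherification (3-exo-tet): the C4 alkoxide displaces the primary tosylate at C6. The configured C4–O bond is kept, so C4 enters the spiro-oxirane unchanged (the descriptor changes only through priorities).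

Step 7
Reactants: 12 4-bromo-2-methoxyphenol
Product: 13 (4-bromo-2-methoxyphenoxy)tri(propan-2-yl)silane
Conditions: TIPSCl, imidazole, DMF, rt
Reagents that add atoms: chlorotri(propan-2-yl)silane, CC(C)[Si](Cl)(C(C)C)C(C)C
Why: Phenol silylation as in step 1, giving an aryl bromide that tolerates Grignard formation.

Step 8
Reactants: 13 (4-bromo-2-methoxyphenoxy)tri(propan-2-yl)silane
Product: 14 {3-methoxy-4-[(triisopropylsilyl)oxy]phenyl}magnesium bromide (THF solution)
Conditions: Mg turnings, BrCH2CH2Br (cat.), THF, reflux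
Reagents that add atoms: magnesium, [Mg]
Why: Grignard reagent formation by magnesium insertion into the aryl bromide; aryl silyl and methyl ethers are inert to the reagent.

Step 9
Reactants: 11 (3R,6S,7R)-6-ArS-7-{[tert-butyl(dimethyl)silyl]oxymethyl}-1,5-dioxaspiro[2.4]heptane; 14 {3-methoxy-4-[(triisopropylsilyl)oxy]phenyl}magnesium bromide
Product: 15 (3S,4R,5S)-5-ArS-3-(ArS-methyl)-4-{[tert-butyl(dimethyl)silyl]oxymethyl}oxolan-3-ol
Conditions: 14 (2.5 equiv), CuI (10 mol%), THF, −30 °C to 0 °C; aqueous work-up
Reagents that add atoms: none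
Why: Copper-catalysed opening of an epoxide by an aryl Grignard reagent, SN2 at the unsubstituted oxirane carbon C6 through an arylcuprate. The C4–O bond is not broken, so the tertiary carbinol keeps the configuration from step 2 and the new benzyl group is cis to C7. Monovalent copper at low temperature should outrun Lewis-acid-induced rearrangement of the oxirane.

Step 10
Reactants: 15 (3S,4R,5S)-5-ArS-3-(ArS-methyl)-4-{[tert-butyl(dimethyl)silyl]oxymethyl}oxolan-3-ol
Product: 16 (3S,4R,5S)-5-(4-hydroxy-3-methoxyphenyl)-3-[(4-hydroxy-3-methoxyphenyl)methyl]-4-(hydroxymethyl)oxolan-3-ol (target)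
Conditions: TBAF (3.5 equiv), AcOH (3.5 equiv), THF, 0 °C to rt
Reagents that add atoms: none
Why: Fluoride cleaves the two aryl silyl ethers and the alkyl silyl ether in one operation. Acetic acid buffers the phenoxides so that the p-hydroxybenzylic ether at C2 should not open to a quinone methide; no acid or hydrogenolysis is involved.

## Compound list

1 | (E)-3-(4-hydroxy-3-methoxyphenyl)prop-2-enal | COc1cc(/C=C/C=O)ccc1O | starting material
2 | (E)-3-{3-methoxy-4-[(triisopropylsilyl)oxy]phenyl}prop-2-enal | COc1cc(/C=C/C=O)ccc1O[Si](C(C)C)(C(C)C)C(C)C | intermediate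
3 | 2,5-bis(hydroxymethyl)-1,4-dioxane-2,5-diol (1,3-dihydroxyacetone dimer) | OCC1(O)COC(O)(CO)CO1 | starting material
4 | 1,3-dihydroxypropan-2-one | OCC(=O)CO | intermediate (not isolated)
5 | (2S,3R,4R)-2-ArS-4-hydroxy-4-(hydroxymethyl)oxolane-3-carbaldehyde | OC[C@@]1(O)CO[C@H](c2ccc(O[Si](C(C)C)(C(C)C)C(C)C)c(OC)c2)[C@H]1C=O | intermediate (not isolated)
6 | (3aS,6S,6aR)-6-ArS-tetrahydro-1H,3H-furo[3,4-c]furan-1,3a(4H)-diol, anomeric mixture at C1 | O1C[C@@]2(O)CO[C@H](c3ccc(O[Si](C(C)C)(C(C)C)C(C)C)c(OC)c3)[C@H]2C1O | intermediate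
7 | (3R,4R,5S)-5-ArS-3,4-bis(hydroxymethyl)oxolan-3-ol | OC[C@@]1(O)CO[C@H](c2ccc(O[Si](C(C)C)(C(C)C)C(C)C)c(OC)c2)[C@H]1CO | intermediate
8 | dibutylstannylene acetal of 7 across the C4 and C6 oxygens (2,2-dibutyl-1,3,2-dioxastannolane spiro-fused at C4) | CCCC[Sn]1(CCCC)OC[C@@]2(O1)CO[C@H](c3ccc(O[Si](C(C)C)(C(C)C)C(C)C)c(OC)c3)[C@H]2CO | intermediate (not isolated)
9 | [(3S,4R,5S)-5-ArS-3-hydroxy-4-(hydroxymethyl)oxolan-3-yl]methyl 4-methylbenzenesulfonate | Cc1ccc(cc1)S(=O)(=O)OC[C@@]1(O)CO[C@H](c2ccc(O[Si](C(C)C)(C(C)C)C(C)C)c(OC)c2)[C@H]1CO | intermediate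
10 | [(3S,4R,5S)-5-ArS-4-{[tert-butyl(dimethyl)silyl]oxymethyl}-3-hydroxyoxolan-3-yl]methyl 4-methylbenzenesulfonate | Cc1ccc(cc1)S(=O)(=O)OC[C@@]1(O)CO[C@H](c2ccc(O[Si](C(C)C)(C(C)C)C(C)C)c(OC)c2)[C@H]1CO[Si](C)(C)C(C)(C)C | intermediate
11 | (3R,6S,7R)-6-ArS-7-{[tert-butyl(dimethyl)silyl]oxymethyl}-1,5-dioxaspiro[2.4]heptane | C1[C@@]2(O1)CO[C@H](c3ccc(O[Si](C(C)C)(C(C)C)C(C)C)c(OC)c3)[C@H]2CO[Si](C)(C)C(C)(C)C | intermediate
12 | 4-bromo-2-methoxyphenol | COc1cc(Br)ccc1O | starting material
13 | (4-bromo-2-methoxyphenoxy)tri(propan-2-yl)silane | COc1cc(Br)ccc1O[Si](C(C)C)(C(C)C)C(C)C | intermediate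
14 | {3-methoxy-4-[(triisopropylsilyl)oxy]phenyl}magnesium bromide | COc1cc([Mg]Br)ccc1O[Si](C(C)C)(C(C)C)C(C)C | intermediate
15 | (3S,4R,5S)-5-ArS-3-(ArS-methyl)-4-{[tert-butyl(dimethyl)silyl]oxymethyl}oxolan-3-ol | COc1cc(C[C@@]2(O)CO[C@H](c3ccc(O[Si](C(C)C)(C(C)C)C(C)C)c(OC)c3)[C@H]2CO[Si](C)(C)C(C)(C)C)ccc1O[Si](C(C)C)(C(C)C)C(C)C | intermediate
16 | (3S,4R,5S)-5-(4-hydroxy-3-methoxyphenyl)-3-[(4-hydroxy-3-methoxyphenyl)methyl]-4-(hydroxymethyl)oxolan-3-ol | COc1cc(C[C@@]2(O)CO[C@H](c3ccc(O)c(OC)c3)[C@H]2CO)ccc1O | target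

## Step count and uncertain steps

Total step count: 10. Longest linear sequence: 8 steps (steps 1 to 6, 9 and 10).

**Step 2 (key step).** The oxa-Michael addition of an aliphatic hydroxyl to a donor-substituted cinnamaldehyde iminium ion may be slow and reversible, so enantiomeric purity could erode by retro-addition. The aldol adduct could also lose water before it is trapped as the lactol, or the channelling of C4 through retro-aldol could be incomplete. The fallback sets out from 2 and returns at 11, replacing the ionic domino by a radical ring closure. Reduction of 2 (DIBAL-H, CH2Cl2, −78 °C) would give (E)-3-ArS-prop-2-en-1-ol F1. Sharpless asymmetric epoxidation (Ti(OiPr)4, L-(+)-diethyl tartrate, tBuOOH) would give [(2S,3S)-3-ArS-oxiran-2-yl]methanol F2. Opening at the benzylic carbon by prop-2-yn-1-ol, mediated by Ti(OiPr)4, with inversion would give (2S,3R)-3-ArS-3-(prop-2-yn-1-yloxy)propane-1,2-diol F3. Primary sulfonylation (TsCl, pyridine) would give (2S,3R)-3-ArS-2-hydroxy-3-(prop-2-yn-1-yloxy)propyl 4-methylbenzenesulfonate F4, which NaH would close to (S)-2-[(R)-ArS(prop-2-yn-1-yloxy)methyl]oxirane F5. Cp2TiCl (made from Cp2TiCl2 and Zn; trivalent titanium) would open the oxirane to the secondary radical at C3, which should cyclise 5-exo-dig onto the alkyne, trans to the aryl group, to [(2S,3R)-2-ArS-4-methylideneoxolan-3-yl]methanol F6. Silylation (TBSCl, imidazole) would give tert-butyl{[(2S,3R)-2-ArS-4-methylideneoxolan-3-yl]methoxy}dimethylsilane F7, and epoxidation with mCPBA on the face away from the C3 substituent should give 11.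

**Step 4.** Sulfonylation could occur at the C7 hydroxyl or at both primary hydroxyls if a six-membered stannylene through the C7 and C4 oxygens competes with the five-membered one. The fallback sets out from 7 and returns at 10, masking the vicinal diol first. Acetonide formation (2,2-dimethoxypropane, PPTS) across the C4/C6 diol would give [(5S,8S,9R)-8-ArS-2,2-dimethyl-1,3,7-trioxaspiro[4.4]nonan-9-yl]methanol F8. Silylation of the only free hydroxyl (TBSCl, imidazole) would give tert-butyl{[(5S,8S,9R)-8-ArS-2,2-dimethyl-1,3,7-trioxaspiro[4.4]nonan-9-yl]methoxy}dimethylsilane F9. Mild hydrolysis of the terminal acetonide (CeCl3·7H2O, oxalic acid, MeCN) would give (3R,4R,5S)-5-ArS-4-{[tert-butyl(dimethyl)silyl]oxymethyl}-3-(hydroxymethyl)oxolan-3-ol F10. Sulfonylation of the only primary hydroxyl left (TsCl, Et3N, DMAP) should give 10.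

**Step 9.** The 2,2-disubstituted oxirane could undergo a MgBr2-induced 1,2-shift to an aldehyde (Meinwald rearrangement) or bromohydrin formation, and attack at a CH2 flanked by a fully substituted carbon may be slow. The fallback sets out from 11 and 13 and returns at 15, changing from a polar to a radical cross-electrophile coupling. LiI/AcOH in THF would open 11 at C6 to (3S,4R,5S)-5-ArS-4-{[tert-butyl(dimethyl)silyl]oxymethyl}-3-(iodomethyl)oxolan-3-ol F11. Nickel-catalysed reductive coupling of F11 with aryl bromide 13 (NiBr2(dme), 4,4'-di-tert-butyl-2,2'-bipyridine, Zn, DMA) should give 15.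

**Step 3.** The open β-hydroxy aldehyde could undergo retro-aldol cleavage under the basic NaBH4 conditions, scrambling C3 and C4 or fragmenting ring A. The fallback sets out from 6 and returns at 7, avoiding a free aldehyde. Oxidation of the lactol (I2, K2CO3, tBuOH) would give (3aS,6S,6aR)-6-ArS-3a-hydroxytetrahydro-1H,3H-furo[3,4-c]furan-1-one F12. Reduction of the lactone with LiBH4 in THF should give 7.

## Further compounds

F1 | step 2 | (E)-3-ArS-prop-2-en-1-ol | COc1cc(/C=C/CO)ccc1O[Si](C(C)C)(C(C)C)C(C)C
F2 | step 2 | [(2S,3S)-3-ArS-oxiran-2-yl]methanol | OC[C@@H]1O[C@H]1c1ccc(O[Si](C(C)C)(C(C)C)C(C)C)c(OC)c1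
F3 | step 2 | (2S,3R)-3-ArS-3-(prop-2-yn-1-yloxy)propane-1,2-diol | OC[C@H](O)[C@H](OCC#C)c1ccc(O[Si](C(C)C)(C(C)C)C(C)C)c(OC)c1
F4 | step 2 | (2S,3R)-3-ArS-2-hydroxy-3-(prop-2-yn-1-yloxy)propyl 4-methylbenzenesulfonate | Cc1ccc(cc1)S(=O)(=O)OC[C@H](O)[C@H](OCC#C)c1ccc(O[Si](C(C)C)(C(C)C)C(C)C)c(OC)c1
F5 | step 2 | (S)-2-[(R)-ArS(prop-2-yn-1-yloxy)methyl]oxirane | C1O[C@@H]1[C@H](OCC#C)c1ccc(O[Si](C(C)C)(C(C)C)C(C)C)c(OC)c1
F6 | step 2 | [(2S,3R)-2-ArS-4-methylideneoxolan-3-yl]methanol | C=C1CO[C@H](c2ccc(O[Si](C(C)C)(C(C)C)C(C)C)c(OC)c2)[C@H]1CO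
F7 | step 2 | tert-butyl{[(2S,3R)-2-ArS-4-methylideneoxolan-3-yl]methoxy}dimethylsilane | C=C1CO[C@H](c2ccc(O[Si](C(C)C)(C(C)C)C(C)C)c(OC)c2)[C@H]1CO[Si](C)(C)C(C)(C)C
F8 | step 4 | [(5S,8S,9R)-8-ArS-2,2-dimethyl-1,3,7-trioxaspiro[4.4]nonan-9-yl]methanol | CC1(C)OC[C@@]2(O1)CO[C@H](c3ccc(O[Si](C(C)C)(C(C)C)C(C)C)c(OC)c3)[C@H]2CO
F9 | step 4 | tert-butyl{[(5S,8S,9R)-8-ArS-2,2-dimethyl-1,3,7-trioxaspiro[4.4]nonan-9-yl]methoxy}dimethylsilane | CC1(C)OC[C@@]2(O1)CO[C@H](c3ccc(O[Si](C(C)C)(C(C)C)C(C)C)c(OC)c3)[C@H]2CO[Si](C)(C)C(C)(C)C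
F10 | step 4 | (3R,4R,5S)-5-ArS-4-{[tert-butyl(dimethyl)silyl]oxymethyl}-3-(hydroxymethyl)oxolan-3-ol | OC[C@@]1(O)CO[C@H](c2ccc(O[Si](C(C)C)(C(C)C)C(C)C)c(OC)c2)[C@H]1CO[Si](C)(C)C(C)(C)C
F11 | step 9 | (3S,4R,5S)-5-ArS-4-{[tert-butyl(dimethyl)silyl]oxymethyl}-3-(iodomethyl)oxolan-3-ol | IC[C@@]1(O)CO[C@H](c2ccc(O[Si](C(C)C)(C(C)C)C(C)C)c(OC)c2)[C@H]1CO[Si](C)(C)C(C)(C)C
F12 | step 3 | (3aS,6S,6aR)-6-ArS-3a-hydroxytetrahydro-1H,3H-furo[3,4-c]furan-1-one | O=C1OC[C@@]2(O)CO[C@H](c3ccc(O[Si](C(C)C)(C(C)C)C(C)C)c(OC)c3)[C@H]21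
A1 | alternative 1 | (4R,5S)-5-ArS-4-{[tert-butyl(dimethyl)silyl]oxymethyl}oxolan-3-one | O=C1CO[C@H](c2ccc(O[Si](C(C)C)(C(C)C)C(C)C)c(OC)c2)[C@H]1CO[Si](C)(C)C(C)(C)C
A2 | alternative 1 | (3R,4R,5S)-5-ArS-3-(ArS-methyl)-4-{[tert-butyl(dimethyl)silyl]oxymethyl}oxolan-3-ol (C4 epimer of 15 in the ring numbering of the text) | COc1cc(C[C@]2(O)CO[C@H](c3ccc(O[Si](C(C)C)(C(C)C)C(C)C)c(OC)c3)[C@H]2CO[Si](C)(C)C(C)(C)C)ccc1O[Si](C(C)C)(C(C)C)C(C)C
A3 | alternative 2 | 1-hydroxy-3-ArS-propan-2-one | COc1cc(CC(=O)CO)ccc1O[Si](C(C)C)(C(C)C)C(C)C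
A4 | alternative 2 | (2S,3R,4S)-2-ArS-4-(ArS-methyl)-4-hydroxyoxolane-3-carbaldehyde | COc1cc(C[C@@]2(O)CO[C@H](c3ccc(O[Si](C(C)C)(C(C)C)C(C)C)c(OC)c3)[C@H]2C=O)ccc1O[Si](C(C)C)(C(C)C)C(C)C
A5 | alternative 2 | (2S,3R,4R)-2-ArS-4-(ArS-methyl)-4-hydroxyoxolane-3-carbaldehyde | COc1cc(C[C@]2(O)CO[C@H](c3ccc(O[Si](C(C)C)(C(C)C)C(C)C)c(OC)c3)[C@H]2C=O)ccc1O[Si](C(C)C)(C(C)C)C(C)C
A6 | alternative 3 | 4-{[(3R,4R,5S)-5-(4-hydroxy-3-methoxyphenyl)-4-(hydroxymethyl)oxolan-3-yl]methyl}-2-methoxyphenol (lariciresinol) | COc1cc(C[C@H]2CO[C@H](c3ccc(O)c(OC)c3)[C@H]2CO)ccc1O
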